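**Plan**
- Retrosynthesis: the C6 ester and the C2–CH2OH bond (Morita–Baylis–Hillman) are cut first, then the ring bonds C3–C4 and C5–C6 together in one [4+2] step; the C4–O bond is traced back to a C4–acetyl bond (Baeyer–Villiger). Target ring numbering used below: C1 C=O, C2 C–CH2OH, C3 =CH, C4 CH–O-isobutyryl, C5 CH–iPr, C6 CH–O-acyl.
- Enabling feature: in the 6-oxy-cyclohex-2-en-1-one ring the C6 oxygen and the enone β-carbon C3 are 1,4-related. Tying C3 back to that oxygen gives a 7-oxabicyclo[2.2.1]heptan-2-one, the retron of a furan cycloaddition. C6, C1, C2, C3 and the C6 oxygen are the five ring atoms of 3-methoxyfuran (C–OMe = C1).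
- Forward: a dearomatizing Diels–Alder reaction of 3-methoxyfuran with (Z)-5-methylhex-3-en-2-one closes the carbocycle as an oxygen-bridged bicycle. Ketalization, Baeyer–Villiger oxidation and isobutyrylation follow; ketal hydrolysis lets the bridge open by E1cB to the 6-hydroxy-enone. C6 esterification, C2 hydroxymethylation and desilylation finish the route.
- Stereochemistry: C4/C5 cis comes from the Z alkene; both groups sit anti to the oxygen bridge (trans to C6–O) through endo addition; the Baeyer–Villiger step proceeds with retention. The cycloadduct is racemic; the absolute configuration is secured by separating the diastereomeric (R,R)-hydrobenzoin ketals in step 5, so at most half of the material is carried on.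

Key step: step 4

**Step 1**
Reactants: 1 3-bromofuran
Product: 2 3-methoxyfuran
Conditions: NaOMe, CuBr (10 mol%), MeOH/NMP, 100 °C
Reagents that add atoms: sodium methoxide, C[O-].[Na+]
Why: Ullmann-type copper-catalysed C–O coupling of a heteroaryl bromide with methoxide, the usual entry to 3-alkoxy five-membered heteroarenes; no stereocenter is formed.

**Step 2**
Reactants: 3 3-methylbut-1-yne
Product: 4 5-methylhex-3-yn-2-one
Conditions: n-BuLi, THF, −78 °C; N-methoxy-N-methylacetamide, −78 → 0 °C; aq. NH4Cl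
Reagents that add atoms: N-methoxy-N-methylacetamide, CC(=O)N(C)OC
Why: The lithium acetylide adds once to the Weinreb amide, whose chelated tetrahedral adduct collapses to the ynone only on work-up; no stereocenter is formed.

**Step 3**
Reactants: 4 5-methylhex-3-yn-2-one
Product: 5 (Z)-5-methylhex-3-en-2-one
Conditions: H2 (1 atm), Pd/CaCO3 poisoned with Pb(OAc)2, quinoline, pentane, 0 °C; used at once
Reagents that add atoms: none
Why: Lindlar-type cis-semihydrogenation delivers both hydrogens to one face of the alkyne and so fixes the Z geometry that later becomes the cis C4/C5 relationship; immediate use should limit Z→E isomerization.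

**Step 4**
Reactants: 2 3-methoxyfuran; 5 (Z)-5-methylhex-3-en-2-one
Product: 6 rac-1-[(1R,4R,5R,6S)-2-methoxy-6-(propan-2-yl)-7-oxabicyclo[2.2.1]hept-2-en-5-yl]ethan-1-one (5-endo-acetyl, 6-endo-isopropyl)
Conditions: CH2Cl2 (2 M), 12 kbar, 23 °C, dark; crude adduct taken on at once
Reagents that add atoms: none
Why: This is a concerted, asynchronous normal-demand [4π+2π] cycloaddition (Diels–Alder) in which the HOMO of 3-methoxyfuran, largest at C2 next to the methoxy carbon, meets the enone LUMO, largest at the β-carbon, so the isopropyl-bearing carbon bonds to furan C2 and the acetyl-bearing carbon to furan C5; the closest known reaction type is the room-temperature Diels–Alder reaction of 3-alkoxyfurans with electron-poor alkenes. The six-membered carbocycle is closed by intermolecular suprafacial [4+2] addition across furan C2/C5, which at the same time creates the 7-oxabicyclo[2.2.1]heptene whose oxygen bridge is the later C6–O bond. The cis relationship of acetyl and isopropyl (C4/C5 of the target) follows from the Z geometry of the dienophile, and their endo position, anti to the oxygen bridge and hence trans to the future C6–O, from the Alder endo approach of the acetyl group. The step needs regioselectivity, secured by the methoxy group, and kinetic endo selectivity, secured by working at 23 °C under pressure, which favours the compact endo transition state and suppresses cycloreversion to the exo isomer. No facial selectivity is available, so 6 should form as a racemate that is resolved in step 5.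

**Step 5**
Reactants: 6 rac-1-[(1R,4R,5R,6S)-2-methoxy-6-(propan-2-yl)-7-oxabicyclo[2.2.1]hept-2-en-5-yl]ethan-1-one; 7 (1R,2R)-1,2-diphenylethane-1,2-diol [(R,R)-hydrobenzoin]
Product: 8 1-[(1R,4R,4'R,5R,5'R,6S)-4',5'-diphenyl-6-(propan-2-yl)-7-oxaspiro[bicyclo[2.2.1]heptane-2,2'-[1,3]dioxolan]-5-yl]ethan-1-one
Conditions: PPTS (cat.), 5 Å MS, CH2Cl2, 0 → 23 °C; the two diastereomers separated on SiO2 or by crystallization
Reagents that add atoms: none
Why: Protonation of the enol ether gives an oxocarbenium ion that the diol traps (transketalization with loss of methanol), which removes the peracid-sensitive alkene and blocks cycloreversion; because the diol is enantiopure and C2-symmetric, the two enantiomers of 6 give exactly two diastereomeric ketals with no new stereocenter, and the (1R,4R,5R,6S) one is carried on.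

**Step 6**
Reactants: 8 1-[(1R,4R,4'R,5R,5'R,6S)-4',5'-diphenyl-6-(propan-2-yl)-7-oxaspiro[bicyclo[2.2.1]heptane-2,2'-[1,3]dioxolan]-5-yl]ethan-1-one
Product: 10 (1R,4R,4'R,5R,5'R,6S)-4',5'-diphenyl-6-(propan-2-yl)-7-oxaspiro[bicyclo[2.2.1]heptane-2,2'-[1,3]dioxolan]-5-ol, via acetate 9 (not isolated)
Conditions: mCPBA, Na2HPO4, CH2Cl2, 40 °C; then K2CO3, MeOH, 23 °C
Reagents that add atoms: 3-chloroperbenzoic acid, OOC(=O)c1cccc(Cl)c1
Why: In the Baeyer–Villiger oxidation the secondary ring carbon migrates in preference to methyl and with retention, so the endo C–acetyl bond becomes the endo C–O bond of target C4; mild methanolysis then frees the alcohol while the ketal survives buffered peracid and base.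

**Step 7**
Reactants: 10 (1R,4R,4'R,5R,5'R,6S)-4',5'-diphenyl-6-(propan-2-yl)-7-oxaspiro[bicyclo[2.2.1]heptane-2,2'-[1,3]dioxolan]-5-ol
Product: 11 (1R,4R,4'R,5R,5'R,6S)-4',5'-diphenyl-6-(propan-2-yl)-7-oxaspiro[bicyclo[2.2.1]heptane-2,2'-[1,3]dioxolan]-5-yl 2-methylpropanoate
Conditions: isobutyryl chloride, pyridine, DMAP (cat.), CH2Cl2, 0 → 23 °C
Reagents that add atoms: isobutyryl chloride, CC(C)C(Cl)=O
Why: DMAP-catalysed O-acylation of the secondary alcohol installs the isobutyrate without touching the carbinol stereocenter.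

**Step 8**
Reactants: 11 (1R,4R,4'R,5R,5'R,6S)-4',5'-diphenyl-6-(propan-2-yl)-7-oxaspiro[bicyclo[2.2.1]heptane-2,2'-[1,3]dioxolan]-5-yl 2-methylpropanoate
Product: 13 (1S,5R,6R)-5-hydroxy-4-oxo-6-(propan-2-yl)cyclohex-2-en-1-yl 2-methylpropanoate, via bicyclic ketone 12 (not isolated)
Conditions: TFA/H2O (9:1), CH2Cl2, 0 °C; then Et3N, CH2Cl2, 0 °C
Reagents that add atoms: water, O
Why: Acid hydrolysis frees the ketone, which can enolize only toward the CH2 group (the other α-carbon is a bridgehead, Bredt's rule), and the enolate expels the bridging oxygen in a strain-releasing E1cB (retro-oxa-Michael) step that forms the C2=C3 enone and leaves that oxygen as the C6 hydroxyl with unchanged configuration at C4, C5 and C6; the trans-5,6 arrangement is also the thermodynamically preferred one, so the α-ketol center should not drift.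

**Step 9**
Reactants: 14 2-[(tert-butyldimethylsilyl)oxy]acetaldehyde; 15 ethyl 2-(triphenyl-λ5-phosphanylidene)propanoate
Product: 16 ethyl (2E)-4-[(tert-butyldimethylsilyl)oxy]-2-methylbut-2-enoate
Conditions: CH2Cl2, 23 °C
Reagents that add atoms: none
Why: Wittig olefination with a stabilized α-methyl ylide should give the (E)-trisubstituted enoate required for the side chain.

**Step 10**
Reactants: 16 ethyl (2E)-4-[(tert-butyldimethylsilyl)oxy]-2-methylbut-2-enoate
Product: 17 (2E)-4-[(tert-butyldimethylsilyl)oxy]-2-methylbut-2-enoic acid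
Conditions: LiOH, THF/MeOH/H2O, 23 °C; then aq. HCl to pH 4, 0 °C
Reagents that add atoms: lithium hydroxide, [Li+].[OH-]
Why: Saponification of the ethyl ester leaves the silyl ether and the alkene geometry intact when the acidification is kept cold and brief.

**Step 11**
Reactants: 13 (1S,5R,6R)-5-hydroxy-4-oxo-6-(propan-2-yl)cyclohex-2-en-1-yl 2-methylpropanoate; 17 (2E)-4-[(tert-butyldimethylsilyl)oxy]-2-methylbut-2-enoic acid
Product: 18 (1R,5S,6S)-5-[(2-methylpropanoyl)oxy]-2-oxo-6-(propan-2-yl)cyclohex-3-en-1-yl (2E)-4-[(tert-butyldimethylsilyl)oxy]-2-methylbut-2-enoate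
Conditions: DCC, DMAP (cat.), CH2Cl2, 0 → 23 °C
Reagents that add atoms: none
Why: Steglich esterification acylates the only free hydroxyl (C6) under near-neutral conditions, so the α-ketol center and the allylic isobutyrate should be preserved.

**Step 12**
Reactants: 18 (1R,5S,6S)-5-[(2-methylpropanoyl)oxy]-2-oxo-6-(propan-2-yl)cyclohex-3-en-1-yl (2E)-4-[(tert-butyldimethylsilyl)oxy]-2-methylbut-2-enoate
Product: 19 (1R,5S,6S)-3-(hydroxymethyl)-5-[(2-methylpropanoyl)oxy]-2-oxo-6-(propan-2-yl)cyclohex-3-en-1-yl (2E)-4-[(tert-butyldimethylsilyl)oxy]-2-methylbut-2-enoate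
Conditions: aq. CH2O (37%), imidazole, NaHCO3 (1 M aq.), THF, 23 °C
Reagents that add atoms: formaldehyde, C=O
Why: Morita–Baylis–Hillman hydroxymethylation: imidazole adds reversibly to C3 of the cyclohexenone, the resulting enolate captures formaldehyde at C2 and the catalyst is expelled; the α-methyl, β-substituted side-chain enoate cannot react in this way and no stereocenter is touched.

**Step 13**
Reactants: 19 (1R,5S,6S)-3-(hydroxymethyl)-5-[(2-methylpropanoyl)oxy]-2-oxo-6-(propan-2-yl)cyclohex-3-en-1-yl (2E)-4-[(tert-butyldimethylsilyl)oxy]-2-methylbut-2-enoate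
Product: 20 (1R,5S,6S)-3-(hydroxymethyl)-5-[(2-methylpropanoyl)oxy]-2-oxo-6-(propan-2-yl)cyclohex-3-en-1-yl (2E)-4-hydroxy-2-methylbut-2-enoate (CNP0254776.1)
Conditions: HF·pyridine, pyridine, THF, 0 → 23 °C
Reagents that add atoms: none
Why: Buffered fluoride cleaves the primary silyl ether without affecting the three esters or the enone, which should give the target.

**Compound list**
1 | 3-bromofuran | Brc1ccoc1 | starting material
2 | 3-methoxyfuran | COc1ccoc1 | intermediate
3 | 3-methylbut-1-yne | CC(C)C#C | starting material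
4 | 5-methylhex-3-yn-2-one | CC(C)C#CC(C)=O | intermediate
5 | (Z)-5-methylhex-3-en-2-one | CC(C)/C=C\C(C)=O | intermediate
6 | rac-1-[(1R,4R,5R,6S)-2-methoxy-6-(propan-2-yl)-7-oxabicyclo[2.2.1]hept-2-en-5-yl]ethan-1-one (racemate; the enantiomer carried on is drawn) | COC1=C[C@@H]2[C@H](C(C)=O)[C@H](C(C)C)[C@H]1O2 | intermediate
7 | (1R,2R)-1,2-diphenylethane-1,2-diol | O[C@H](c1ccccc1)[C@H](O)c1ccccc1 | starting material
8 | 1-[(1R,4R,4'R,5R,5'R,6S)-4',5'-diphenyl-6-(propan-2-yl)-7-oxaspiro[bicyclo[2.2.1]heptane-2,2'-[1,3]dioxolan]-5-yl]ethan-1-one | C12(O[C@H](c3ccccc3)[C@@H](c3ccccc3)O1)C[C@@H]3[C@H](C(C)=O)[C@H](C(C)C)[C@H]2O3 | intermediate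
9 | (1R,4R,4'R,5R,5'R,6S)-4',5'-diphenyl-6-(propan-2-yl)-7-oxaspiro[bicyclo[2.2.1]heptane-2,2'-[1,3]dioxolan]-5-yl acetate | C12(O[C@H](c3ccccc3)[C@@H](c3ccccc3)O1)C[C@@H]3[C@H](OC(C)=O)[C@H](C(C)C)[C@H]2O3 | intermediate (not isolated)
10 | (1R,4R,4'R,5R,5'R,6S)-4',5'-diphenyl-6-(propan-2-yl)-7-oxaspiro[bicyclo[2.2.1]heptane-2,2'-[1,3]dioxolan]-5-ol | C12(O[C@H](c3ccccc3)[C@@H](c3ccccc3)O1)C[C@@H]3[C@H](O)[C@H](C(C)C)[C@H]2O3 | intermediate
11 | (1R,4R,4'R,5R,5'R,6S)-4',5'-diphenyl-6-(propan-2-yl)-7-oxaspiro[bicyclo[2.2.1]heptane-2,2'-[1,3]dioxolan]-5-yl 2-methylpropanoate | C12(O[C@H](c3ccccc3)[C@@H](c3ccccc3)O1)C[C@@H]3[C@H](OC(=O)C(C)C)[C@H](C(C)C)[C@H]2O3 | intermediate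
12 | (1R,4R,5R,6S)-2-oxo-6-(propan-2-yl)-7-oxabicyclo[2.2.1]heptan-5-yl 2-methylpropanoate (numbering as in 6) | O=C1C[C@@H]2[C@H](OC(=O)C(C)C)[C@H](C(C)C)[C@H]1O2 | intermediate (not isolated)
13 | (1S,5R,6R)-5-hydroxy-4-oxo-6-(propan-2-yl)cyclohex-2-en-1-yl 2-methylpropanoate | O[C@H]1C(=O)C=C[C@H](OC(=O)C(C)C)[C@@H]1C(C)C | intermediate
14 | 2-[(tert-butyldimethylsilyl)oxy]acetaldehyde | O=CCO[Si](C)(C)C(C)(C)C | starting material
15 | ethyl 2-(triphenyl-λ5-phosphanylidene)propanoate | CCOC(=O)C(C)=P(c1ccccc1)(c1ccccc1)c1ccccc1 | starting material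
16 | ethyl (2E)-4-[(tert-butyldimethylsilyl)oxy]-2-methylbut-2-enoate | C/C(=C\CO[Si](C)(C)C(C)(C)C)C(=O)OCC | intermediate
17 | (2E)-4-[(tert-butyldimethylsilyl)oxy]-2-methylbut-2-enoic acid | C/C(=C\CO[Si](C)(C)C(C)(C)C)C(=O)O | intermediate
18 | (1R,5S,6S)-5-[(2-methylpropanoyl)oxy]-2-oxo-6-(propan-2-yl)cyclohex-3-en-1-yl (2E)-4-[(tert-butyldimethylsilyl)oxy]-2-methylbut-2-enoate | C/C(=C\CO[Si](C)(C)C(C)(C)C)C(=O)O[C@H]1C(=O)C=C[C@H](OC(=O)C(C)C)[C@@H]1C(C)C | intermediate
19 | (1R,5S,6S)-3-(hydroxymethyl)-5-[(2-methylpropanoyl)oxy]-2-oxo-6-(propan-2-yl)cyclohex-3-en-1-yl (2E)-4-[(tert-butyldimethylsilyl)oxy]-2-methylbut-2-enoate | C/C(=C\CO[Si](C)(C)C(C)(C)C)C(=O)O[C@H]1C(=O)C(CO)=C[C@H](OC(=O)C(C)C)[C@@H]1C(C)C | intermediate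
20 | (1R,5S,6S)-3-(hydroxymethyl)-5-[(2-methylpropanoyl)oxy]-2-oxo-6-(propan-2-yl)cyclohex-3-en-1-yl (2E)-4-hydroxy-2-methylbut-2-enoate | C/C(=C\CO)C(=O)O[C@H]1C(=O)C(CO)=C[C@H](OC(=O)C(C)C)[C@@H]1C(C)C | target

**Totals**
Total step count: 13. Longest linear sequence: 10 steps (steps 2, 3, 4, 5, 6, 7, 8, 11, 12, 13).

**Steps most likely to fail**

Step 4. The Z-disubstituted enone may add slowly, so that cycloreversion, Z→E isomerization of 5 or competing exo addition erode the relative configuration. The fallback sets out from 2 and returns at 11. Compound 2 is combined with commercial (E)-5-methylhex-3-en-2-one, which is more reactive and configurationally stable, to give the trans-configured cycloadducts F1; any endo/exo mixture is acceptable. Transketalization with 7 gives the ketals F2, Baeyer–Villiger oxidation the acetates F3 and methanolysis the alcohols F4. Dess–Martin oxidation gives the ring ketone F5, which can enolize only toward the isopropyl-bearing carbon. KN(SiMe3)2 followed by isobutyric anhydride gives the enol isobutyrate F6; at this stage the stereochemistry at the two former dienophile carbons is erased and only two hydrobenzoin diastereomers remain, which are separated. Hydrogenation over Rh/Al2O3 (H2, 1 atm, EtOAc) should add both hydrogens to the exo face of the strained bicyclic alkene and deliver 11 with the isobutyrate and isopropyl groups endo.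

Step 8. Ketal hydrolysis next to the bridgehead oxygen may be sluggish, and under the basic opening conditions the product may lose isobutyric acid and aromatize. The fallback sets out from 11 and returns at 13. The hydrobenzoin ketal is removed under neutral conditions by hydrogenolysis (H2, Pd(OH)2/C, EtOAc) and ketone 12 is isolated. Soft enolization with tert-butyldimethylsilyl triflate and Et3N at −78 °C should open the bridge by silyl-triflate-assisted β-elimination and trap the oxygen as the silyl ether, (1S,5R,6S)-5-[(tert-butyldimethylsilyl)oxy]-4-oxo-6-(propan-2-yl)cyclohex-2-en-1-yl 2-methylpropanoate F7, so that no free alkoxide is present. HF·pyridine then gives 13.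

Step 12. During the slow amine-catalysed hydroxymethylation the doubly acylated enone may undergo acyl transfer from the α-acyloxy ketone or base-induced elimination and aromatization. The fallback sets out from 18 and returns at 19. α-Iodination with I2 and pyridine in CH2Cl2 gives the 2-iodoenone, (1R,5R,6S)-3-iodo-5-[(2-methylpropanoyl)oxy]-2-oxo-6-(propan-2-yl)cyclohex-3-en-1-yl (2E)-4-[(tert-butyldimethylsilyl)oxy]-2-methylbut-2-enoate F8. Stille coupling with (tributylstannyl)methanol (Pd(PPh3)4, dioxane, 80 °C) then installs the hydroxymethyl group under neutral conditions.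

**Further compounds**
F1 | step 4 | rac-1-[(1R,4R,5R,6R)-2-methoxy-6-(propan-2-yl)-7-oxabicyclo[2.2.1]hept-2-en-5-yl]ethan-1-one (trans adducts; the 5-endo-acetyl-6-exo-isopropyl isomer is drawn) | COC1=C[C@@H]2[C@H](C(C)=O)[C@@H](C(C)C)[C@H]1O2
F2 | step 4 | (R,R)-hydrobenzoin ketals of F1 (stereoisomer mixture; one isomer drawn) | C12(O[C@H](c3ccccc3)[C@@H](c3ccccc3)O1)C[C@@H]3[C@H](C(C)=O)[C@@H](C(C)C)[C@H]2O3
F3 | step 4 | corresponding 5-acetates (stereoisomer mixture; one isomer drawn) | C12(O[C@H](c3ccccc3)[C@@H](c3ccccc3)O1)C[C@@H]3[C@H](OC(C)=O)[C@@H](C(C)C)[C@H]2O3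
F4 | step 4 | corresponding 5-alcohols (stereoisomer mixture; one isomer drawn) | C12(O[C@H](c3ccccc3)[C@@H](c3ccccc3)O1)C[C@@H]3[C@H](O)[C@@H](C(C)C)[C@H]2O3
F5 | step 4 | (1R,4R,4'R,5'R)-4',5'-diphenyl-6-(propan-2-yl)-7-oxaspiro[bicyclo[2.2.1]heptane-2,2'-[1,3]dioxolan]-5-one (C6 epimers, together with the (1S,4S) series) | C12(O[C@H](c3ccccc3)[C@@H](c3ccccc3)O1)C[C@@H]3C(=O)C(C(C)C)[C@H]2O3
F6 | step 4 | (1R,4R,4'R,5'R)-4',5'-diphenyl-6-(propan-2-yl)-7-oxaspiro[bicyclo[2.2.1]hept[5]ene-2,2'-[1,3]dioxolan]-5-yl 2-methylpropanoate (after separation from the (1S,4S) diastereomer) | C12(O[C@H](c3ccccc3)[C@@H](c3ccccc3)O1)C[C@@H]3C(OC(=O)C(C)C)=C(C(C)C)[C@H]2O3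
F7 | step 8 | (1S,5R,6S)-5-[(tert-butyldimethylsilyl)oxy]-4-oxo-6-(propan-2-yl)cyclohex-2-en-1-yl 2-methylpropanoate | C[Si](C)(C(C)(C)C)O[C@H]1C(=O)C=C[C@H](OC(=O)C(C)C)[C@@H]1C(C)C
F8 | step 12 | (1R,5R,6S)-3-iodo-5-[(2-methylpropanoyl)oxy]-2-oxo-6-(propan-2-yl)cyclohex-3-en-1-yl (2E)-4-[(tert-butyldimethylsilyl)oxy]-2-methylbut-2-enoate | C/C(=C\CO[Si](C)(C)C(C)(C)C)C(=O)O[C@H]1C(=O)C(I)=C[C@H](OC(=O)C(C)C)[C@@H]1C(C)C
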